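(All constants are assumed, and the outcome is calculated.)

The slowness of this flask lies in the release of target from ternary complex, which takes 7.14 × 10⁻⁴ s per event, far longer than the 7.45 × 10⁻⁶ s enzyme needs to meet starting material.

in all of them: starting material 0.017 M; enzyme 0.90 µM; added ligand 0.45 µM

| flask | second substrate | time | remark |
|---|---|---|---|
| delta | 0.0221 M (fed, over 7.50 s) | 15 s | a stirred flask in which second substrate is dosed at a steady rate over 7.50 s without added volume, worked up at 15 s |
| theta | 0.0221 M | 15 s | a closed flask charged with all of it at once and left for 15 s |
| epsilon | 0.0221 M |  | one stirred flow tank at steady state, fed with the mixture as stated, mean residence time 75.0 s |
| alpha | 0.0221 M |  | one stirred flow tank at steady state, fed with the mixture as stated, mean residence time 15 s |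

    starting material + target ⇌ idle adduct, settled at all times (K1 = 2700 M⁻¹)
    second substrate + starting complex ⇌ ternary complex (K2 = 110 M⁻¹, k2 = 1.7 × 10⁶ M⁻¹ s⁻¹)
    ternary complex → enzyme + target (k3 = 1400 s⁻¹)
    enzyme + added ligand ⇌ idle complex, settled at all times (K4 = 3.2 × 10⁶ M⁻¹)
    starting material + enzyme ⇌ starting complex (K5 = 120 M⁻¹, k5 = 7.9 × 10⁶ M⁻¹ s⁻¹)

- percent here means starting material units held: one idle adduct counts as two
- what is said of target includes idle adduct
- the stated concentrations are those of everything mixed, before any reaction; amounts are the same in each set-up
- the feed brings no volume worth counting
- in an amount of target, one idle adduct counts as one target
- run time (delta): 15 s

1. the set-up with the highest amount of target at the outlet or at the end, in percent of the starting material put in ("none" if the first two lie within 2 percentage points) (delta / theta / epsilon / alpha / none)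
2. amount of target at the outlet or at the end, in percent of the starting material put in, delta
3. amount of target at the outlet or at the end, in percent of the starting material put in, theta
4. amount of target at the outlet or at the end, in percent of the starting material put in, epsilon
5. amount of target at the outlet or at the end, in percent of the starting material put in, alpha

Turnovers give the measure. The clearing time is the time in which the whole enzyme charge, standing as ternary complex, would turn out one charge of starting material as target: 13.5 s. The working share is the fraction of enzyme actually standing as ternary complex. Target, as a fraction of the charge, is then the mean working share times the time in a flask, and the outlet share times the residence time in a tank, both divided by the clearing time.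

The reckoning here follows theta in slow motion. In the first instants enzyme binds its partners and added ligand. The way back from ternary complex runs 11.0 times faster than release, and the way back from starting complex runs faster still, so the binding steps stand near balance and release is the rate-limiting step. Write g for the starting-complex constant times [starting material], h for the ternary-complex constant times [second substrate], and l for the idle-complex constant times [added ligand], taken at its charge, which overstates it. The working share is then gh divided by the sum of one, g, gh and l, which gives 52.5% at the start.

In the middle, each new target meets starting material with a binding strength of 46 at the start and becomes idle adduct, so [starting material] falls twice as fast as target forms.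

For the end, take [starting material] down to 0.00425 M, with [second substrate] at 0.0157 M. The share is then 23.0%, and the mean of the two shares is 37.8%. Over 1.11 clearing times, theta reaches 42.0% target. Two units per target would leave 16.0% of the starting material, less than the 25.0% assumed, so this figure leans high. Epsilon has 5.56 clearing times, so this reckoning puts it first.

The forecast gives 36.5% for delta, 42% for theta, 53% for epsilon and 34% for alpha, with epsilon best: “Residence or batch time is therefore what matters”.

The simulation gives 36.6% for delta, 42.0% for theta, 53.0% for epsilon and 34.2% for alpha, with epsilon best.

Theta's result means a mean working share of 37.8%. The neighbour of delta with 1.5 × 10⁻⁶ M of enzyme has a clearing time of 8.10 s, and its 49.9% target means a mean share of 26.9%. Theta has not come to rest at 15 s: by 150 s target stands at 76.9% there, and at 76.6% in delta. Theta's idle adduct still holds 44.5% and its ternary complex stands at 1.06%. Reckoned by the clearing time with the working share held at that value, the 23.1% of target still short of the full charge in theta comes to a further 294 s.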